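The numbers in the tables stem from a simulated flask for substances that don't exist, noise included.

14.1% of the charge as target is the quick number for the flask, and it rests on freezing one quantity, c(dissolved gas).

| setting | east | south-west | flask |
|---|---|---|---|
| starting material | 0.070 M (fed, over 2.0 min) | 0.11 M (fed, over 2.0 min) | 0.14 M (fed, over 2.0 min) |
| gas phase | 49 mM (held) | 49 mM (held) | 49 mM (held) |
| remark | run made earlier | run made earlier |  |
| time |  |  | 40 min |

| run | time / min | target / % |
|---|---|---|
| east | 0.667 | 2.1 |
| east | 1.33 | 7.3 |
| east | 3.00 | 16.0 |
| east | 6.00 | 3.1 |
| east | 15.0 | 1.1 |
| east | 30.0 | 0.2 |
| south-west | 0.667 | 3.9 |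
| south-west | 1.33 | 8.8 |
| south-west | 3.00 | 12.2 |
| south-west | 6.00 | 3.1 |
| south-west | 15.0 | 1.2 |
| south-west | 30.0 | 0.3 |

(readings scatter by 1 percentage point)

- the moment within 40 min at which there is most target
- the amount of target, in percent of the starting material charged, at that time
- earliest time at which at least nineteen twentieths of that best amount are there, in min
- latest time at which they still are, in min

- at the start none of the gas is dissolved
- reactions considered so far: dissolved gas -> decomposed reagent; gas phase <-> dissolved gas; starting material -> side product; starting material + dissolved gas -> target; target -> over-reaction product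
- percentages count the whole charge, also what has not yet gone in

At 1.33 min the target reads 7.3% in the east run and 8.8% in the south-west run, so these readings do not fall as the charge rises from 0.070 M to 0.11 M. A steady c(dissolved gas) gives such a picture: the step to target is then pseudo-first-order in starting material, and with the same dosing time and the same c(dissolved gas), percentages of the charge follow one curve. Both runs show their highest reading at 3.00 min: 16.0% and 12.2%. These differ by 3.8 percentage points against a scatter of 1 point, so the freezing is rough. Their mean, called here the frozen-gas share, is a reading of that common curve at 3.00 min, taken as the height of its top. This reckoning therefore puts the flask at about 14.1%, with the top near 3.00 min. The readings stand too far apart in time to place open and shut.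

The forecast gives tbest 2.4 min, best 11%, open 1.85 min and shut 3 min, on this ground: “So the dissolved-gas pool runs out, and it runs out sooner at higher loading.” The two part on whether c(dissolved gas) holds at the higher charge, and the best of the forecast lies 3.1 points lower than the frozen-gas share.

The flask gives tbest 2.58 min, best 14.5%, open 2.17 min and shut 3.08 min.

    dissolved gas → decomposed reagent (k = 0.0130 s⁻¹)
    gas phase ⇌ dissolved gas, rate k2*(csat - [dissolved gas]) (kL = 0.0250 s⁻¹)
    starting material → side product (k = 0.00720 s⁻¹)
    starting material + dissolved gas → target (k = 0.240 L mol⁻¹ s⁻¹)
    target → over-reaction product (k = 0.0130 s⁻¹)

In the flask, c(dissolved gas) stands at 0.0227 M after 2.00 min and at 0.0238 M after 2.58 min, and the frozen-gas share of 14.1% lies 0.40 points below the best of this flask. The neighbour charged with 0.56 M stays under the frozen-gas share by a factor of 1.62, with a best of 8.69%.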